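The runs stem from a simulated flask for substances that don't exist.

The nucleophile of the dawn flask has three ways open: it attacks the electrophile, which makes target and sets acid free; it takes up that acid as protonated nucleophile, though the free base can take the acid too; or two nucleophile condense with each other.

| setting | dawn | autumn | flask |
|---|---|---|---|
| electrophile | 0.59 M | 0.59 M | 0.59 M |
| nucleophile | 1.8 equiv | 1.8 equiv | 1.80 equiv |
| free base | 1.5 equiv | 1 equiv | 1.50 equiv |
| remark | the very flask that is asked about, followed so far | run made earlier |  |
| time |  |  | 6.0 h |

- dawn (time / min: electrophile / %, target / %): 8.00: 66.2, 35.1; 20.0: 55.3, 45.4; 40.0: 50.6, 48.5; 60.0: 49.9, 50.5; 80.0: 47.0, 52.9; 120: 47.3, 52.4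
- autumn (time / h: electrophile / %, target / %): 1.00: 49.1, 51.0; 2.00: 47.5, 51.9; 3.00: 47.5, 52.8; 4.00: 45.4, 55.2; 5.00: 46.3, 55.1; 6.00: 42.7, 54.8

(readings scatter by 1 percentage point)

- steps thought possible: electrophile + nucleophile -> acid set free + target; nucleophile + acid set free <-> protonated nucleophile; acid set free + free base <-> salt of the base; 2 nucleophile -> self-condensation product
- the earlier runs do not show how much of nucleophile is bound; that part of a forecast is a guess

- part of the electrophile that has reacted at 6.0 h
- share of the unused nucleophile that is free and not bound as protonated nucleophile, at 6.0 h

Does the stall follow the free base? At 2.00 h the autumn run, on 1 equiv of free base, holds 47.5% electrophile, and the dawn run, on 1.5 equiv, holds 47.3% at 120 min: a gap of 0.2 percentage points, with a scatter of 1 point. So what does a target cost? The nucleophile price, the nucleophile charged per target standing, reads 3.44 in the dawn run at 120 min, while the attack itself takes one. The autumn run shows 54.8% target at 6.00 h, a price of 3.28, so the reckoning here, on that scattered reading from a run with less free base, puts the dawn flask near that much target at 6.0 h. The earlier runs do not show how much nucleophile is bound, so the free share stays a guess.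

The forecast gives 56% and 80%: “Base exceeds acid by about 1 equiv, so most nucleophile should be free, unless the base is weak”.

The dawn flask gives 56.3% reacted and a free share of 0.831%.

    electrophile + nucleophile → acid set free + target (k = 0.00166 /M/s)
    nucleophile + acid set free ⇌ protonated nucleophile, settled at all times (K = 3570 /M)
    acid set free + free base ⇌ salt of the base (K = 1.30 /M, k = 0.0450 /M/s)
    2 nucleophile → self-condensation product (k = 0.00137 /M/s)

At 6.00 h the dawn flask holds 0.262 M protonated nucleophile and its price stands at 3.19; the nucleophile, the limiting reagent, keeps 0.21% of its charge unbound, less than the 96% kept by the free base. The neighbour flask, charged with 0.450 equiv of nucleophile, should hold 13.1% target at the price read from the dawn run; at 6.00 h it holds 23.5%, a price of 1.91.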